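In a one-step world every E charged ends as Z, so the alder run, with equal charges of G and E, should climb towards 120 mM of Z; instead its readings stand at 29.0 mM at 5.2 h and 29.6 mM at 6.4 h.

| flask | G | E | time |
|---|---|---|---|
| alder | 120 mM | 120 mM |  |
| oak | 240 mM | 120 mM |  |
| ash | 120 mM | 360 mM |  |
| elm | 120 mM | 120 mM | 19 h |

- alder run (time / h: [Z] / mM): 0.23: 4.3; 0.70: 8.4; 1.3: 15.8; 2.1: 19.9; 3.0: 24.6; 4.0: 26.7; 5.2: 29.0; 6.4: 29.6
- oak run (time / h: [Z] / mM): 0.23: 6.6; 0.70: 18.3; 1.3: 27.1; 2.1: 37.2; 3.0: 40.8; 4.0: 44.7; 5.2: 47.4; 6.4: 46.8
- ash run (time / h: [Z] / mM): 0.23: 13.6; 0.70: 34.1; 1.3: 50.0; 2.1: 60.2; 3.0: 67.5; 4.0: 70.6; 5.2: 71.0; 6.4: 71.4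

(each reading ± 0.6 mM)

- Overall: G + E -> Z.
- Constant volume, constant temperature.
- A reading of a species includes what of it is bound.
- An order is taken over about fifteen percent of the charge, up and down.

* the exponent of [G] in the starting rate at the charge of the alder run (at the point where two percent of the G have become Z) (one fixed amount of Z, the same in the runs compared)
* the exponent of [E] in the starting rate at the charge of the alder run (at the point where two percent of the G have become Z)
* Z in the elm run at 19 h, as a share of the G charged

I therefore keep books on E, taking each Z as one E spent. In the alder run 120 mM of E goes in and 29.6 mM is booked to Z, which leaves 90.4 mM not in Z. The G charge stands the same 90.4 mM above that Z, and I enter the E not in Z as one lump, whether spent by a route that gives no Z or still unspent.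

The two entries then make one number, which I call the capture odds: E booked to Z divided by E not booked to Z, at the last reading of a run. It is a ratio of amounts at the end of a run, not a ratio of rates. The alder run gives 0.327. The oak run, with 240 mM of G, gives 0.639, which is nearly twice as much for twice the G.

Read as a power of the G charge, the odds give 0.965, and I take that as my order in [G]. For [E] I leave the books and compare the readings at 0.70 h in the ash and alder runs, which give 1.28. The elm run has the alder charge, and the last alder step of 0.600 mM is about one standard deviation, so I close its books at the alder odds, which is 24.7% of the G.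

The forecast differs from my figures, giving 0.85, 1.15 and 25.6% on the view that “the active agent probably dies”.

The flask gives 1.1, 1.5 and 25.0%.

    2 E ⇌ E2, settled at all times (6.510 M⁻¹)
    G + E2 → Z + E (4.824 M⁻¹ h⁻¹)
    Z + E → J (0.8748 M⁻¹ h⁻¹)
    E → Zo (0.2308 h⁻¹)

The elm run's share is 30.0 mM of Z, so its capture odds are 0.333, against 0.327 in the alder run. The oak run starts 2.1 times as fast as the alder run at the same Z, beside an odds ratio of 1.95. The ash run starts 4.3 times as fast as the alder run, and its odds read 0.247.

Readings and results are calculated with made-up constants.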